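## The problem

CNP0079001.0 (22) has no stereocentre and no ring fusion, so the task is purely one of regiochemistry on two crowded benzene rings. Two bibenzyl units, each with a 4-hydroxy-3-methoxyphenethyl arm, are joined through a single methylene carbon. In ring A the bridge sits on the carbon between the hydroxyl and the arylethyl chain, with the methoxy group para to it. In ring B the bridge sits on the carbon between the hydroxyl and the methoxy group, with the chain para to it. Each inner ring therefore carries one free and one methylated oxygen that must be told apart, and the bridge has four ortho substituents. A direct electrophilic benzylation of a ring B bibenzyl would have to prefer the position between the two oxygens over the two positions beside the chain, which cannot be relied on. The four free phenols make the final compound sensitive to air. The diarylmethane, flanked by oxygen on both rings, can lose its benzyl group after ipso protonation, and any ring A benzylic halide ionises easily. The enabling feature is in ring B: the sequence C(OH)–C(bridge)–C(OMe)–CH is an acetoacetate benzylated at its central carbon, and the remaining C(chain)–CH pair is an alkyne. The CH carbon lies ortho to the hydroxyl and para to the methoxy group, so it can carry a carboxyl that activates the alkyne and later leaves as carbon dioxide.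

## Retrosynthesis

**22 back to 20.** The four O–benzyl bonds and the C–CO2H bond on the ring B CH carbon are cut, via acid 21. Benzyl is used for all three protected phenols and for the ester, so that a single neutral hydrogenolysis unmasks everything and no acid touches the diarylmethane. The ester carbon is ortho to the hydroxyl and para to the methoxy group, where a benzoic acid decarboxylates on heating. The forward reactions only need to be mild.

**20 back to 17 and 7.** Ring B is opened at the CH–C(chain) bond and at the C(OH)–C(ester) bond. This gives the 2-benzylated 1,3-dimethoxy-1-silyloxybutadiene 17 and the alkynoate 7. Against a union of two finished rings, this cut has the bridge carbon already bonded to the central diene carbon, so its place between the two oxygens is fixed. The oxygens differentiate themselves: the ketene acetal carbon becomes the phenol and the enol ether carbon keeps its methyl group. The forward step must pair the diene CH2 terminus with the β-carbon of the alkynoate and must tolerate a hindered diene.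

**17 back to 13 and 14.** The silyl ketene acetal 17 comes from enol ether 16 by γ-deprotonation and O-silylation, and 16 from keto ester 15 by O-methylation. Cutting the bond between the bridge carbon and the acetoacetate central carbon leads to the ring A benzylic bromide 13 and methyl acetoacetate 14. The forward alkylation is standard enolate chemistry; its only demand is that the labile bromide be used at once.

**13 back to 10 and 2.** Bromide 13 comes from alcohol 12 and ester 11. The bibenzyl CH2–CH2 bond of 11 is cut to the ortho-toluate 10, used as its lateral anion, and the benzylic bromide 2. An entry through a stilbene, ring formylation and Lewis-acid ortho-demethylation was set aside: the alkene reduction and the demethylating Lewis acid would both endanger the aryl benzyl ethers, and the formylation is not fully regioselective. In 10 the carboxyl carbon (the future bridge), the ortho oxygen, the para methoxy group and the methyl that becomes the chain are already in place.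

**10 back to 8.** Two O–C bonds are cut, through 9. In methyl orsellinate 8 the 2-hydroxyl is hydrogen-bonded to the ester, so the 4-hydroxyl is methylated first and the 2-hydroxyl benzylated afterwards.

**7 back to 2, 3 and 6.** The ester C–C bond is cut to the terminal alkyne 5 and benzyl chloroformate 6. Alkyne 5 comes from silyl alkyne 4, made by propargylation of bromide 2 with the anion of silylpropyne 3. Bromide 2, from the commercial alcohol 1, thus supplies both arylethyl arms of the target.

## Roads not taken

**Alternative 1:** The cut removes both outer rings at their aryl–vinyl bonds. A divinyl diarylmethane A1 and two equivalents of the aryl bromide A2 would be joined by a double Heck reaction under a zerovalent palladium–triarylphosphine catalyst to give bis-stilbene A3. Hydrogenation and acid removal of the methoxymethyl groups would then give 22.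
- Merits: the step is catalytic and well understood, it installs both identical arms late and at once, and the alkene geometry does not matter.
- Weak points: the hard part is not addressed. A1 already contains the tetra-ortho-substituted diarylmethane with both OH/OMe patterns, so its synthesis needs the very regiocontrolled union of rings A and B that is the crux. A2 is an electron-rich bromide, both couplings must go to completion, and the endgame needs an acidic deprotection on an acid-labile diarylmethane.
- Comparison: the Heck step is probably more reliable than the cycloaddition chosen here, and its endgame is no longer. Against this, the chosen plan makes ring B with the bridge already in place and needs one type of protecting group only.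

**Alternative 2:** The cut goes through ring A. The 4-methoxy-2-pyranone A4, carrying the arylethyl chain at C6, and the ring B ethynyl ketone A5 would combine on heating by Diels–Alder addition across pyrone C3 and C6. Decarboxylative aromatisation of the bridged lactone would give benzophenone A6.
- Merits: A4 is a stable diene that is not moisture-sensitive, the regiochemistry follows from the polarisation of both partners, and gas extrusion makes the step irreversible.
- Weak points: A6 lacks the ring A hydroxyl, which would have to be introduced by a late C–H oxidation next to a hindered ketone. That ketone must then be reduced to the methylene. Such pyranones are sluggish dienes, and A5 is a fully substituted ring B that needs its own regiocontrolled synthesis.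
- Comparison: A4 is easier to handle than the silyl ketene acetal 17, which is a real advantage. The chosen plan sets against it that ring B emerges with every substituent correctly placed and that its extra carbon leaves by itself, whereas A6 is one oxidation short on ring A and one too high at the bridge.

**Alternative 3:** The cut again goes through ring A. Cyclobutenone A7 and methoxyacetylene A8 would react on heating: electrocyclic opening to a vinylketene, [2+2] addition of A8, a second ring opening and 6π closure. The product is phenol A9, the tri-O-benzyl ether of 22.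
- Merits: ring A appears with the free hydroxyl ortho to the bridge, the methoxy group para and the chain in place, with reliable regiochemistry for an alkoxyalkyne. A9 is one hydrogenolysis from 22, a shorter endgame than the chosen one, with no traceless group.
- Weak points: A7 is a 3,4-disubstituted cyclobutenone with a large benzyl group at C4, for which no general preparation exists. A8 is volatile and unstable. Ring B must again be complete beforehand, so the demanding step falls late on the most valuable material.
- Comparison: in the key step and the endgame this road is better. The chosen plan sets against it that both partners, 17 and 7, come from commodity materials by standard enolate and acetylide chemistry. It also builds the ring that is hardest to reach by substitution, while ring A comes ready-made from an orsellinate.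

Key step: step 13

## Route

Remark: 16 and 17 are expected as mixtures of double-bond isomers and 15 and 18 as racemates; none of this survives into the achiral target, so these SMILES carry no configuration, and 1, 3, 6, 8 and 14 are taken as catalogue compounds.

Step 1
Reactants: 1 [4-(benzyloxy)-3-methoxyphenyl]methanol
Product: 2 1-(benzyloxy)-4-(bromomethyl)-2-methoxybenzene
Conditions: PBr3 (0.4 equiv), Et2O, 0 °C
Reagents that add atoms: phosphorus tribromide, BrP(Br)Br
Why: Bromination of a benzylic alcohol through its dibromophosphite by SN2 displacement; the aryl benzyl ether is inert and the bromide is used without storage.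

Step 2
Reactants: 2 1-(benzyloxy)-4-(bromomethyl)-2-methoxybenzene; 3 trimethyl(prop-1-yn-1-yl)silane
Product: 4 {4-[4-(benzyloxy)-3-methoxyphenyl]but-1-yn-1-yl}trimethylsilane
Conditions: 3, n-BuLi, THF, −78 °C; then 2, −78 °C → rt
Reagents that add atoms: none
Why: Propargylic lithiation of the silylpropyne and SN2 alkylation by a benzylic bromide; the silyl group blocks the alkyne terminus and directs attack to the propargylic carbon, not the allenyl one.

Step 3
Reactants: 4 {4-[4-(benzyloxy)-3-methoxyphenyl]but-1-yn-1-yl}trimethylsilane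
Product: 5 1-(benzyloxy)-4-(but-3-yn-1-yl)-2-methoxybenzene
Conditions: K2CO3 (cat.), MeOH, rt
Reagents that add atoms: none
Why: Methanolysis of an alkynyl C–Si bond under mild base, a standard protodesilylation that leaves ethers untouched.

Step 4
Reactants: 5 1-(benzyloxy)-4-(but-3-yn-1-yl)-2-methoxybenzene; 6 benzyl chloroformate
Product: 7 benzyl 5-[4-(benzyloxy)-3-methoxyphenyl]pent-2-ynoate
Conditions: n-BuLi, THF, −78 °C; then 6, −78 → 0 °C
Reagents that add atoms: none
Why: Acylation of a lithium acetylide with a chloroformate, the usual route to alk-2-ynoates; inverse addition to excess 6 suppresses double addition.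

Step 5
Reactants: 8 methyl 2,4-dihydroxy-6-methylbenzoate (methyl orsellinate)
Product: 9 methyl 2-hydroxy-4-methoxy-6-methylbenzoate
Conditions: MeI (1.05 equiv), K2CO3, acetone, rt → 40 °C
Reagents that add atoms: iodomethane, CI
Why: Williamson etherification; the 2-hydroxyl is hydrogen-bonded to the ester carbonyl and much less nucleophilic, so one equivalent of MeI methylates the 4-hydroxyl selectively, as is well known for orsellinates.

Step 6
Reactants: 9 methyl 2-hydroxy-4-methoxy-6-methylbenzoate
Product: 10 methyl 2-(benzyloxy)-4-methoxy-6-methylbenzoate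
Conditions: BnBr, K2CO3, DMF, 60 °C
Reagents that add atoms: benzyl bromide, BrCc1ccccc1
Why: Williamson benzylation of the remaining chelated phenol, which needs only a dipolar solvent and moderate heat.

Step 7
Reactants: 10 methyl 2-(benzyloxy)-4-methoxy-6-methylbenzoate; 2 1-(benzyloxy)-4-(bromomethyl)-2-methoxybenzene
Product: 11 methyl 2-(benzyloxy)-6-{2-[4-(benzyloxy)-3-methoxyphenyl]ethyl}-4-methoxybenzoate
Conditions: LiN(iPr)2 (1.2 equiv), THF, −78 °C; then 2, −78 → −20 °C
Reagents that add atoms: none
Why: Lateral metalation of an ortho-toluate gives an ester-stabilised benzylic anion that is alkylated by the benzylic bromide (SN2), a reaction established for 2,4-dialkoxy-6-methylbenzoates; low temperature and a slight excess of base suppress self-condensation.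

Step 8
Reactants: 11 methyl 2-(benzyloxy)-6-{2-[4-(benzyloxy)-3-methoxyphenyl]ethyl}-4-methoxybenzoate
Product: 12 (2-(benzyloxy)-6-{2-[4-(benzyloxy)-3-methoxyphenyl]ethyl}-4-methoxyphenyl)methanol
Conditions: LiAlH4, THF, 0 °C → rt
Reagents that add atoms: none
Why: Hydride reduction of a hindered benzoate to the benzylic alcohol; aryl ethers are inert to LiAlH4.

Step 9
Reactants: 12 (2-(benzyloxy)-6-{2-[4-(benzyloxy)-3-methoxyphenyl]ethyl}-4-methoxyphenyl)methanol
Product: 13 1-(benzyloxy)-3-{2-[4-(benzyloxy)-3-methoxyphenyl]ethyl}-2-(bromomethyl)-5-methoxybenzene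
Conditions: PBr3 (0.4 equiv), Et2O, −10 °C; cold aqueous NaHCO3 wash; crude used at once
Reagents that add atoms: phosphorus tribromide, BrP(Br)Br
Why: Bromination of a benzylic alcohol with PBr3 as in step 1; the product is an ionisable 2,4-dialkoxybenzyl bromide and is therefore carried forward cold and unpurified.

Step 10
Reactants: 13 1-(benzyloxy)-3-{2-[4-(benzyloxy)-3-methoxyphenyl]ethyl}-2-(bromomethyl)-5-methoxybenzene; 14 methyl acetoacetate
Product: 15 methyl 2-(2-(benzyloxy)-6-{2-[4-(benzyloxy)-3-methoxyphenyl]ethyl}-4-methoxybenzyl)-3-oxobutanoate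
Conditions: 14 (2.5 equiv), NaH (2.4 equiv), THF, 0 °C; then 13, 0 °C → rt
Reagents that add atoms: none
Why: Acetoacetic ester C-alkylation by a soft, very reactive benzylic bromide; the excess of sodium enolate intercepts the bromide quickly and limits dialkylation.

Step 11
Reactants: 15 methyl 2-(2-(benzyloxy)-6-{2-[4-(benzyloxy)-3-methoxyphenyl]ethyl}-4-methoxybenzyl)-3-oxobutanoate
Product: 16 methyl 2-(2-(benzyloxy)-6-{2-[4-(benzyloxy)-3-methoxyphenyl]ethyl}-4-methoxybenzyl)-3-methoxybut-2-enoate
Conditions: HC(OMe)3, H2SO4 (cat.), MeOH, rt; then toluene, 90 °C (−MeOH)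
Reagents that add atoms: trimethyl orthoformate, COC(OC)OC
Why: Acid-catalysed ketalisation with an orthoester and loss of methanol, the standard route to the 3-methoxybut-2-enoates from which these dienes are made; any β,γ-unsaturated isomer gives the same dienolate in step 12.

Step 12
Reactants: 16 methyl 2-(2-(benzyloxy)-6-{2-[4-(benzyloxy)-3-methoxyphenyl]ethyl}-4-methoxybenzyl)-3-methoxybut-2-enoate
Product: 17 {[2-(2-(benzyloxy)-6-{2-[4-(benzyloxy)-3-methoxyphenyl]ethyl}-4-methoxybenzyl)-1,3-dimethoxybuta-1,3-dien-1-yl]oxy}trimethylsilane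
Conditions: LiN(iPr)2, THF, −78 °C; Me3SiCl, −78 → 0 °C; pentane, filtration under Ar, used crude
Reagents that add atoms: chlorotrimethylsilane, C[Si](C)(C)Cl
Why: Kinetic γ-deprotonation of the β-methoxy enoate gives the extended enolate, which the hard silyl chloride traps on oxygen to give the vinylketene acetal; the benzylic CH2 on C2 is not conjugated to the carbonyl and is much less acidic.

Step 13
Reactants: 17 {[2-(2-(benzyloxy)-6-{2-[4-(benzyloxy)-3-methoxyphenyl]ethyl}-4-methoxybenzyl)-1,3-dimethoxybuta-1,3-dien-1-yl]oxy}trimethylsilane; 7 benzyl 5-[4-(benzyloxy)-3-methoxyphenyl]pent-2-ynoate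
Product: 20 benzyl 3-(2-(benzyloxy)-6-{2-[4-(benzyloxy)-3-methoxyphenyl]ethyl}-4-methoxybenzyl)-2-hydroxy-6-{2-[4-(benzyloxy)-3-methoxyphenyl]ethyl}-4-methoxybenzoate, via mixed-ketal cycloadduct 18 (not isolated), via aryl trimethylsilyl ether 19 (not isolated)
Conditions: 7 (1.5 equiv), toluene, 120 °C, sealed tube; then 1 M HCl, THF, rt
Reagents that add atoms: none
Why: The diene 17, raised in energy by three oxygen donors, and the alkynoate 7 combine in a normal-demand, strongly asynchronous Diels–Alder reaction: the unsubstituted CH2 terminus bonds to the β-carbon of 7 and the ketene acetal carbon to the α-carbon, either concertedly or by Michael addition and closure of the allenoate carbon onto the silyloxy(methoxy)carbenium ion. The six-membered ring is thus closed intermolecularly in a 4+2 mode and gives the cyclohexa-1,4-diene 18. Loss of methanol from the mixed ketal carbon and the ring CH2 aromatises 18 to silyl ether 19, which dilute acid cleaves to phenol 20; loss of the silyl group first would lead to the same phenol through the dienone. The closest known reactions are the additions of 1,3-dimethoxy-1-silyloxybutadienes, 2-alkyl congeners included, to propiolates and but-2-ynoates, which give 2-hydroxy-4-methoxybenzoates. No lasting stereocentre is formed, since the quaternary carbon of 18 becomes planar on aromatisation. The selectivity needed is regiochemical, the chain para to the bridge and the ester ortho to the new hydroxyl. It is secured by the polarity match between the nucleophilic diene terminus and the electrophilic β-carbon of the ynoate; the reverse pairing has no electronic support. The benzyl ethers and the benzyl ester are inert to the heat and to the brief acid treatment.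

Step 14
Reactants: 20 benzyl 3-(2-(benzyloxy)-6-{2-[4-(benzyloxy)-3-methoxyphenyl]ethyl}-4-methoxybenzyl)-2-hydroxy-6-{2-[4-(benzyloxy)-3-methoxyphenyl]ethyl}-4-methoxybenzoate
Product: 21 2-hydroxy-3-{2-hydroxy-6-[2-(4-hydroxy-3-methoxyphenyl)ethyl]-4-methoxybenzyl}-6-[2-(4-hydroxy-3-methoxyphenyl)ethyl]-4-methoxybenzoic acid
Conditions: H2 (1 atm), 10% Pd/C, EtOAc–MeOH, rt
Reagents that add atoms: none
Why: Hydrogenolysis of three aryl benzyl ethers and one benzyl ester under neutral conditions; the diarylmethane C–C bonds and the methyl ethers are not affected.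

Step 15
Reactants: 21 2-hydroxy-3-{2-hydroxy-6-[2-(4-hydroxy-3-methoxyphenyl)ethyl]-4-methoxybenzyl}-6-[2-(4-hydroxy-3-methoxyphenyl)ethyl]-4-methoxybenzoic acid
Product: 22 2-{2-hydroxy-6-[2-(4-hydroxy-3-methoxyphenyl)ethyl]-4-methoxybenzyl}-5-[2-(4-hydroxy-3-methoxyphenyl)ethyl]-3-methoxyphenol (CNP0079001.0)
Conditions: degassed DMF, 130 °C, Ar
Reagents that add atoms: none
Why: Thermal protodecarboxylation of a 2-hydroxy-4-alkoxy-6-alkylbenzoic acid by ipso protonation at the carbon ortho to OH and para to OMe, the behaviour known for orsellinic-type and cannabinoid acids near this temperature.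

## Compound list

1 | [4-(benzyloxy)-3-methoxyphenyl]methanol | OCc1ccc(OCc2ccccc2)c(OC)c1 | starting material
2 | 1-(benzyloxy)-4-(bromomethyl)-2-methoxybenzene | BrCc1ccc(OCc2ccccc2)c(OC)c1 | intermediate
3 | trimethyl(prop-1-yn-1-yl)silane | CC#C[Si](C)(C)C | starting material
4 | {4-[4-(benzyloxy)-3-methoxyphenyl]but-1-yn-1-yl}trimethylsilane | C[Si](C)(C)C#CCCc1ccc(OCc2ccccc2)c(OC)c1 | intermediate
5 | 1-(benzyloxy)-4-(but-3-yn-1-yl)-2-methoxybenzene | C#CCCc1ccc(OCc2ccccc2)c(OC)c1 | intermediate
6 | benzyl chloroformate | O=C(Cl)OCc1ccccc1 | starting material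
7 | benzyl 5-[4-(benzyloxy)-3-methoxyphenyl]pent-2-ynoate | O=C(OCc1ccccc1)C#CCCc1ccc(OCc2ccccc2)c(OC)c1 | intermediate
8 | methyl 2,4-dihydroxy-6-methylbenzoate (methyl orsellinate) | COC(=O)c1c(C)cc(O)cc1O | starting material
9 | methyl 2-hydroxy-4-methoxy-6-methylbenzoate | COC(=O)c1c(C)cc(OC)cc1O | intermediate
10 | methyl 2-(benzyloxy)-4-methoxy-6-methylbenzoate | COC(=O)c1c(C)cc(OC)cc1OCc1ccccc1 | intermediate
11 | methyl 2-(benzyloxy)-6-{2-[4-(benzyloxy)-3-methoxyphenyl]ethyl}-4-methoxybenzoate | COC(=O)c1c(CCc2ccc(OCc3ccccc3)c(OC)c2)cc(OC)cc1OCc1ccccc1 | intermediate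
12 | (2-(benzyloxy)-6-{2-[4-(benzyloxy)-3-methoxyphenyl]ethyl}-4-methoxyphenyl)methanol | OCc1c(CCc2ccc(OCc3ccccc3)c(OC)c2)cc(OC)cc1OCc1ccccc1 | intermediate
13 | 1-(benzyloxy)-3-{2-[4-(benzyloxy)-3-methoxyphenyl]ethyl}-2-(bromomethyl)-5-methoxybenzene | BrCc1c(CCc2ccc(OCc3ccccc3)c(OC)c2)cc(OC)cc1OCc1ccccc1 | intermediate
14 | methyl acetoacetate | COC(=O)CC(C)=O | starting material
15 | methyl 2-(2-(benzyloxy)-6-{2-[4-(benzyloxy)-3-methoxyphenyl]ethyl}-4-methoxybenzyl)-3-oxobutanoate (racemic) | COC(=O)C(Cc1c(OCc2ccccc2)cc(OC)cc1CCc1ccc(OCc2ccccc2)c(OC)c1)C(C)=O | intermediate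
16 | methyl 2-(2-(benzyloxy)-6-{2-[4-(benzyloxy)-3-methoxyphenyl]ethyl}-4-methoxybenzyl)-3-methoxybut-2-enoate (E/Z mixture) | COC(=O)C(Cc1c(OCc2ccccc2)cc(OC)cc1CCc1ccc(OCc2ccccc2)c(OC)c1)=C(C)OC | intermediate
17 | {[2-(2-(benzyloxy)-6-{2-[4-(benzyloxy)-3-methoxyphenyl]ethyl}-4-methoxybenzyl)-1,3-dimethoxybuta-1,3-dien-1-yl]oxy}trimethylsilane (ketene acetal isomers) | C=C(OC)C(Cc1c(OCc2ccccc2)cc(OC)cc1CCc1ccc(OCc2ccccc2)c(OC)c1)=C(OC)O[Si](C)(C)C | intermediate
18 | benzyl 5-(2-(benzyloxy)-6-{2-[4-(benzyloxy)-3-methoxyphenyl]ethyl}-4-methoxybenzyl)-2-{2-[4-(benzyloxy)-3-methoxyphenyl]ethyl}-4,6-dimethoxy-6-[(trimethylsilyl)oxy]cyclohexa-1,4-diene-1-carboxylate (racemic, not isolated) | COC1(O[Si](C)(C)C)C(Cc2c(OCc3ccccc3)cc(OC)cc2CCc2ccc(OCc3ccccc3)c(OC)c2)=C(OC)CC(CCc2ccc(OCc3ccccc3)c(OC)c2)=C1C(=O)OCc1ccccc1 | intermediate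
19 | benzyl 3-(2-(benzyloxy)-6-{2-[4-(benzyloxy)-3-methoxyphenyl]ethyl}-4-methoxybenzyl)-6-{2-[4-(benzyloxy)-3-methoxyphenyl]ethyl}-4-methoxy-2-[(trimethylsilyl)oxy]benzoate (not isolated) | C[Si](C)(C)Oc1c(Cc2c(OCc3ccccc3)cc(OC)cc2CCc2ccc(OCc3ccccc3)c(OC)c2)c(OC)cc(CCc2ccc(OCc3ccccc3)c(OC)c2)c1C(=O)OCc1ccccc1 | intermediate
20 | benzyl 3-(2-(benzyloxy)-6-{2-[4-(benzyloxy)-3-methoxyphenyl]ethyl}-4-methoxybenzyl)-2-hydroxy-6-{2-[4-(benzyloxy)-3-methoxyphenyl]ethyl}-4-methoxybenzoate | O=C(OCc1ccccc1)c1c(O)c(Cc2c(OCc3ccccc3)cc(OC)cc2CCc2ccc(OCc3ccccc3)c(OC)c2)c(OC)cc1CCc1ccc(OCc2ccccc2)c(OC)c1 | intermediate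
21 | 2-hydroxy-3-{2-hydroxy-6-[2-(4-hydroxy-3-methoxyphenyl)ethyl]-4-methoxybenzyl}-6-[2-(4-hydroxy-3-methoxyphenyl)ethyl]-4-methoxybenzoic acid | O=C(O)c1c(O)c(Cc2c(O)cc(OC)cc2CCc2ccc(O)c(OC)c2)c(OC)cc1CCc1ccc(O)c(OC)c1 | intermediate
22 | 2-{2-hydroxy-6-[2-(4-hydroxy-3-methoxyphenyl)ethyl]-4-methoxybenzyl}-5-[2-(4-hydroxy-3-methoxyphenyl)ethyl]-3-methoxyphenol (CNP0079001.0) | COc1cc(O)c(Cc2c(O)cc(CCc3ccc(O)c(OC)c3)cc2OC)c(CCc2ccc(O)c(OC)c2)c1 | target

## Step count and risks

Total step count: 15. Longest linear sequence: 11 steps (8 to 22, steps 5 to 15). The alkynoate branch has 4 steps (1 to 7).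

**Step 13 (key step).** The diene carries a substituent at C2 and a fully substituted ketene acetal carbon, and the alkyne is internal. Ring formation may therefore be slow enough that hydrolysis or thermal oxygen-to-carbon silyl migration of 17, returning it to 16, outruns it. The fallback gives up the ring synthesis and joins two finished rings by aryllithium addition. It sets out from alcohol 12 and bromide 2 and comes back at 22.
- MnO2 oxidises 12 to 2-(benzyloxy)-6-{2-[4-(benzyloxy)-3-methoxyphenyl]ethyl}-4-methoxybenzaldehyde F1.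
- Bromide 2 and PPh3 give {[4-(benzyloxy)-3-methoxyphenyl]methyl}triphenylphosphonium bromide F2.
- The ylide of F2 (KOtBu) is condensed with 3-methoxy-5-(methoxymethoxy)benzaldehyde F3, made from commercial 3-hydroxy-5-methoxybenzaldehyde and chloromethyl methyl ether. This gives 1-(benzyloxy)-2-methoxy-4-{2-[3-methoxy-5-(methoxymethoxy)phenyl]ethenyl}benzene F4 as an E/Z mixture.
- Diimide (TsNHNH2, NaOAc) saturates the alkene without touching the benzyl ether and gives 1-(benzyloxy)-2-methoxy-4-{2-[3-methoxy-5-(methoxymethoxy)phenyl]ethyl}benzene F5.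
- n-BuLi at 0 °C metalates F5 at the ring carbon between the methoxy and methoxymethoxy groups (directed ortho metalation). Addition to F1 gives the diarylmethanol F6.
- Hydrogenolysis over Pd/C removes the three benzyl ethers and the doubly benzylic hydroxyl and gives the mono(methoxymethyl) ether F7 of the target. HCl in methanol then frees 22.

**Step 10 (with step 9).** Bromide 13 carries ortho- and para-alkoxy groups and ionises readily. It may alkylate the electron-rich rings of its neighbours or hydrolyse before the enolate captures it, and O-alkylation or dialkylation can add to the loss. The fallback avoids the halide. It sets out from 12 and comes back at 15.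
- Methyl chloroformate and pyridine convert 12 into the stable (2-(benzyloxy)-6-{2-[4-(benzyloxy)-3-methoxyphenyl]ethyl}-4-methoxyphenyl)methyl methyl carbonate F8.
- F8 benzylates 14 in a palladium-catalysed benzylic substitution of the Tsuji–Trost type. The zerovalent palladium catalyst is formed from [Pd(C3H5)(cod)]BF4 and 1,1'-bis(diphenylphosphino)ferrocene, and the methoxide released on ionisation serves as the base.

**Step 11.** With an α-branched keto ester, ketal formation and loss of methanol may stop short and leave a mixture of ketone, ketal and enol ether that cannot be distilled. The fallback replaces the methyl enol ether by a silyl enol ether and methylates after the ring is made. It sets out from 15 and comes back at 20.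
- Me3SiCl and Et3N give methyl 2-(2-(benzyloxy)-6-{2-[4-(benzyloxy)-3-methoxyphenyl]ethyl}-4-methoxybenzyl)-3-[(trimethylsilyl)oxy]but-2-enoate F9.
- LiN(iPr)2 and Me3SiCl give the 1-methoxy-1,3-bis(trimethylsilyloxy)buta-1,3-diene F10 that carries the ring A benzyl group at C2.
- Cycloaddition of F10 with 7 and acid work-up give benzyl 3-(2-(benzyloxy)-6-{2-[4-(benzyloxy)-3-methoxyphenyl]ethyl}-4-methoxybenzyl)-6-{2-[4-(benzyloxy)-3-methoxyphenyl]ethyl}-2,4-dihydroxybenzoate F11.
- MeI and K2CO3 methylate only the 4-hydroxyl of F11, because the 2-hydroxyl is hydrogen-bonded to the ester as in step 5. This gives 20.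

**Step 15.** At the temperature of decarboxylation the free tetraphenol may oxidise. Ipso protonation of ring B at the bridge-bearing carbon may also expel the ring A benzyl group, so the bridge could be lost or scrambled. The fallback decarboxylates before the phenols are freed. It sets out from 20 and comes back at 22.
- KOH in aqueous DMSO hydrolyses the benzyl ester to 3-(2-(benzyloxy)-6-{2-[4-(benzyloxy)-3-methoxyphenyl]ethyl}-4-methoxybenzyl)-6-{2-[4-(benzyloxy)-3-methoxyphenyl]ethyl}-2-hydroxy-4-methoxybenzoic acid F12.
- Warming F12 in DMF gives 2-(2-(benzyloxy)-6-{2-[4-(benzyloxy)-3-methoxyphenyl]ethyl}-4-methoxybenzyl)-5-{2-[4-(benzyloxy)-3-methoxyphenyl]ethyl}-3-methoxyphenol F13, which has a single free hydroxyl.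
- Hydrogenolysis of F13 over Pd/C at room temperature gives 22.

## Further compounds

F1 | step 13 | 2-(benzyloxy)-6-{2-[4-(benzyloxy)-3-methoxyphenyl]ethyl}-4-methoxybenzaldehyde | O=Cc1c(CCc2ccc(OCc3ccccc3)c(OC)c2)cc(OC)cc1OCc1ccccc1
F2 | step 13 | {[4-(benzyloxy)-3-methoxyphenyl]methyl}triphenylphosphonium bromide | COc1cc(C[P+](c2ccccc2)(c2ccccc2)c2ccccc2)ccc1OCc1ccccc1.[Br-]
F3 | step 13 | 3-methoxy-5-(methoxymethoxy)benzaldehyde | COCOc1cc(OC)cc(C=O)c1
F4 | step 13 | 1-(benzyloxy)-2-methoxy-4-{2-[3-methoxy-5-(methoxymethoxy)phenyl]ethenyl}benzene (E/Z mixture) | COCOc1cc(OC)cc(C=Cc2ccc(OCc3ccccc3)c(OC)c2)c1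
F5 | step 13 | 1-(benzyloxy)-2-methoxy-4-{2-[3-methoxy-5-(methoxymethoxy)phenyl]ethyl}benzene | COCOc1cc(OC)cc(CCc2ccc(OCc3ccccc3)c(OC)c2)c1
F6 | step 13 | (2-(benzyloxy)-6-{2-[4-(benzyloxy)-3-methoxyphenyl]ethyl}-4-methoxyphenyl)(4-{2-[4-(benzyloxy)-3-methoxyphenyl]ethyl}-2-methoxy-6-(methoxymethoxy)phenyl)methanol (racemic) | COCOc1cc(CCc2ccc(OCc3ccccc3)c(OC)c2)cc(OC)c1C(O)c1c(OCc2ccccc2)cc(OC)cc1CCc1ccc(OCc2ccccc2)c(OC)c1
F7 | step 13 | 3-[2-(4-hydroxy-3-methoxyphenyl)ethyl]-2-{4-[2-(4-hydroxy-3-methoxyphenyl)ethyl]-2-methoxy-6-(methoxymethoxy)benzyl}-5-methoxyphenol | COCOc1cc(CCc2ccc(O)c(OC)c2)cc(OC)c1Cc1c(O)cc(OC)cc1CCc1ccc(O)c(OC)c1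
F8 | step 10 | (2-(benzyloxy)-6-{2-[4-(benzyloxy)-3-methoxyphenyl]ethyl}-4-methoxyphenyl)methyl methyl carbonate | COC(=O)OCc1c(CCc2ccc(OCc3ccccc3)c(OC)c2)cc(OC)cc1OCc1ccccc1
F9 | step 11 | methyl 2-(2-(benzyloxy)-6-{2-[4-(benzyloxy)-3-methoxyphenyl]ethyl}-4-methoxybenzyl)-3-[(trimethylsilyl)oxy]but-2-enoate | COC(=O)C(Cc1c(OCc2ccccc2)cc(OC)cc1CCc1ccc(OCc2ccccc2)c(OC)c1)=C(C)O[Si](C)(C)C
F10 | step 11 | 2-(2-(benzyloxy)-6-{2-[4-(benzyloxy)-3-methoxyphenyl]ethyl}-4-methoxybenzyl)-1-methoxy-1,3-bis[(trimethylsilyl)oxy]buta-1,3-diene | C=C(O[Si](C)(C)C)C(Cc1c(OCc2ccccc2)cc(OC)cc1CCc1ccc(OCc2ccccc2)c(OC)c1)=C(OC)O[Si](C)(C)C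
F11 | step 11 | benzyl 3-(2-(benzyloxy)-6-{2-[4-(benzyloxy)-3-methoxyphenyl]ethyl}-4-methoxybenzyl)-6-{2-[4-(benzyloxy)-3-methoxyphenyl]ethyl}-2,4-dihydroxybenzoate | O=C(OCc1ccccc1)c1c(O)c(Cc2c(OCc3ccccc3)cc(OC)cc2CCc2ccc(OCc3ccccc3)c(OC)c2)c(O)cc1CCc1ccc(OCc2ccccc2)c(OC)c1
F12 | step 15 | 3-(2-(benzyloxy)-6-{2-[4-(benzyloxy)-3-methoxyphenyl]ethyl}-4-methoxybenzyl)-6-{2-[4-(benzyloxy)-3-methoxyphenyl]ethyl}-2-hydroxy-4-methoxybenzoic acid | O=C(O)c1c(O)c(Cc2c(OCc3ccccc3)cc(OC)cc2CCc2ccc(OCc3ccccc3)c(OC)c2)c(OC)cc1CCc1ccc(OCc2ccccc2)c(OC)c1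
F13 | step 15 | 2-(2-(benzyloxy)-6-{2-[4-(benzyloxy)-3-methoxyphenyl]ethyl}-4-methoxybenzyl)-5-{2-[4-(benzyloxy)-3-methoxyphenyl]ethyl}-3-methoxyphenol | Oc1cc(CCc2ccc(OCc3ccccc3)c(OC)c2)cc(OC)c1Cc1c(OCc2ccccc2)cc(OC)cc1CCc1ccc(OCc2ccccc2)c(OC)c1
A1 | alternative 1 | 1-ethenyl-2-[4-ethenyl-2-methoxy-6-(methoxymethoxy)benzyl]-5-methoxy-3-(methoxymethoxy)benzene | COCOc1cc(OC)cc(C=C)c1Cc1c(OCOC)cc(C=C)cc1OC
A2 | alternative 1 | 1-(benzyloxy)-4-bromo-2-methoxybenzene | COc1cc(Br)ccc1OCc1ccccc1
A3 | alternative 1 | bis-stilbene diarylmethane, both alkenes E | COCOc1cc(OC)cc(/C=C/c2ccc(OCc3ccccc3)c(OC)c2)c1Cc1c(OCOC)cc(/C=C/c2ccc(OCc3ccccc3)c(OC)c2)cc1OC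
A4 | alternative 2 | 6-{2-[4-(benzyloxy)-3-methoxyphenyl]ethyl}-4-methoxy-2H-pyran-2-one | COc1cc(CCc2ccc(OCc3ccccc3)c(OC)c2)oc(=O)c1
A5 | alternative 2 | 1-(2-(benzyloxy)-4-{2-[4-(benzyloxy)-3-methoxyphenyl]ethyl}-6-methoxyphenyl)prop-2-yn-1-one | C#CC(=O)c1c(OCc2ccccc2)cc(CCc2ccc(OCc3ccccc3)c(OC)c2)cc1OC
A6 | alternative 2 | (2-(benzyloxy)-4-{2-[4-(benzyloxy)-3-methoxyphenyl]ethyl}-6-methoxyphenyl)(2-{2-[4-(benzyloxy)-3-methoxyphenyl]ethyl}-4-methoxyphenyl)methanone | COc1ccc(C(=O)c2c(OCc3ccccc3)cc(CCc3ccc(OCc4ccccc4)c(OC)c3)cc2OC)c(CCc2ccc(OCc3ccccc3)c(OC)c2)c1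
A7 | alternative 3 | 4-(2-(benzyloxy)-4-{2-[4-(benzyloxy)-3-methoxyphenyl]ethyl}-6-methoxybenzyl)-3-{2-[4-(benzyloxy)-3-methoxyphenyl]ethyl}cyclobut-2-en-1-one (racemic) | O=C1C=C(CCc2ccc(OCc3ccccc3)c(OC)c2)C1Cc1c(OCc2ccccc2)cc(CCc2ccc(OCc3ccccc3)c(OC)c2)cc1OC
A8 | alternative 3 | methoxyethyne (methoxyacetylene) | C#COC
A9 | alternative 3 | 2-(2-(benzyloxy)-4-{2-[4-(benzyloxy)-3-methoxyphenyl]ethyl}-6-methoxybenzyl)-3-{2-[4-(benzyloxy)-3-methoxyphenyl]ethyl}-5-methoxyphenol | COc1cc(O)c(Cc2c(OCc3ccccc3)cc(CCc3ccc(OCc4ccccc4)c(OC)c3)cc2OC)c(CCc2ccc(OCc3ccccc3)c(OC)c2)c1
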